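**Conventions used throughout.** Atoms are numbered in the germacranolide manner: C1 is the furanone ketone, C2=C3 the furanone alkene, C4=C5 the Z ring alkene (C15 on C4), C6 carries the lactone oxygen, C7 the lactone carbon C11, C8 the tiglate, C9 is CH2, C10 is the quaternary carbon (methyl C14, ring oxygen to C3), and C11, C12, C13 are the lactone α-carbon, carbonyl and methylene. PMB is 4-methoxybenzyl. Compound numbers 1–32 are those of the steps below.

## The problem

Target 32 is a 3(2H)-furanone (C10, C1, C2, C3, O) whose C3 and C10 are joined by the six-carbon chain C4–C9; this gives a strained oxygen-bridged ten-membered carbocycle, onto whose C6–C7 bond a γ-lactone is fused. The target SMILES places H6 and H7 on the same face, so the lactone is cis-fused, and the descriptors are 4Z, 6S, 7R, 8R, 10R with an E tiglate. C10 is quaternary and separated from the contiguous triad C6–C7–C8 by a methylene group, so it cannot be relied on to control that triad. The triad therefore has to be set by a reagent and relayed internally, not left to the folding of a medium ring. The α-methylene lactone, the push–pull dienyl furanone, the primary allylic alcohol and the C8 ester are all base- and nucleophile-sensitive; the C8 oxygen sits where it can attack C12 and translactonise, so these groups should appear last. The enabling feature is the O–C–O pattern on C6, C7, C8: an acetate unit tethered to O6 can attack C7 of a trans C7–C8 epoxide from the side opposite the epoxide oxygen. That single invertive event forms C7–C11, closes the lactone, and leaves O8 on C8 with its configuration. If the acetate carbon carries a phosphonate, the same carbon later becomes the C13 methylene carrier. The remaining difficulty is to close the nine-membered oxacycle (O, C3–C10) at a bond where neither geometry nor configuration is at stake.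

## Retrosynthesis

**32 back to 27.** The C15 PMB ether is cut first (31), then the C8 acyl–oxygen bond (29 and tigloyl chloride 30), then C11=C13 (phosphono lactone 27 and formaldehyde 28). This order keeps the Michael acceptor and the free allylic alcohol out of every basic or organometallic step. The forward reactions must be mild: the methylenation must not let O8 reach C12, and the acylation must not deconjugate the tiglate.

**27 back to 25 (C7–C11).** Cutting C7–C11 turns the lactone into the C6 phosphonoacetate of a trans-7,8-epoxide. The neighbouring cut at C6–C7 (allylation of a C6 aldehyde) would have to set C6 and C7 inside the ring; lactonisation of a preformed C12 acid would leave C7 and C8 to be made separately. The chosen cut reduces three stereocentres to one epoxy alcohol of defined configuration. It asks the forward reaction for attack at C7 rather than C8 and for C6–O anti to C7–O.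

**25 back to 24 (C4=C5).** The ring is opened at the trisubstituted alkene by ring-closing metathesis. Closing at C7=C8 instead would require an E alkene in the nine-membered ring, and the epoxide would then be introduced on a trans-cycloalkene that exposes only one face. Which face is exposed is fixed by the planar chirality of the ring, not by a reagent, so C7 and C8 would be left to chance. Closure at C4=C5 creates no stereocentre and only the ring-cis alkene is possible. Precursor 24 is acyclic apart from the furanone and already holds every stereocentre; closure of this kind of furanone-bridged nine-membered ring at this position by metathesis of a 1,1-disubstituted alkene is a known ring closure.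

**24 back to 21 (C6–O, epoxide oxygen).** A titanium–tartrate epoxidation of a secondary allylic alcohol gives the erythro epoxy alcohol, whereas the key step needs threo. The C6–O bond is therefore cut with inversion: 24 comes from erythro alcohol 22 and acid 23 by Mitsunobu esterification, which installs the tether and corrects C6 in one operation. Alcohol 22 comes from dienol 21 by Sharpless epoxidation run as a kinetic resolution, so that C7 and C8 are set by the tartrate and C6 is selected by the same catalyst.

**21 back to 17 (C5–C6, C7=C8).** Dienol 21 is cut at C5–C6 to E-enal 19 and vinylmagnesium bromide 20. Enal 19 is cut at C7=C8 to allyl furanone 17 and crotonaldehyde 18 by cross-metathesis. The E geometry, which becomes the trans epoxide, is the thermodynamic outcome of cross-metathesis with an enal. No selectivity is asked of the Grignard addition, because the resolution follows.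

**17 back to 8 and 14 (O–C3, C1–C2).** The furanone is opened at O–C3 to α′-hydroxy ynone 16, whose 5-endo cyclisation is reliable under gold catalysis. Ynone 16 is cut at C1–C2 into Weinreb amide 8 and enyne 14. This makes the furanone from two small pieces and places the C4 methylidene, needed later for ring closure, on the alkyne partner from the start.

**8 back to 1 (C9–C10).** Amide 8 comes from allyl dioxolanone 6 and amine salt 7; 6 comes from dioxolanone 3 and allyl bromide 4; 3 comes from (S)-lactic acid 1 and pivalaldehyde 2. The allyl group is C8–C9 plus the carbon lost in cross-metathesis, so the quaternary centre arrives in two steps with the correct (R) configuration and needs no redox adjustment.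

**14 back to 9.** Enyne 14 is the desilylated form of 13, which is cut at C3–C4 into vinyl bromide 11 and trimethylsilylacetylene 12. Ether 11 comes from 2,3-dibromopropene 9 and 4-methoxybenzyl alcohol 10.

## Roads not taken

**Alternative 1:** The ten-membered ring is uncovered, not closed. A transannular C1–C6 bond is added retrosynthetically, so the carbocycle becomes two fused six-membered rings with hydroxyls on both fusion carbons. In the forward direction, glycol cleavage of that ditertiary cis-diol breaks the fusion bond and gives trione A1 with ketones at C1 and C6.
- Merits: no medium-ring cyclisation and no high dilution; the Z C4=C5 alkene is inherited from a cyclohexenone; C7, C8 and C10 can be set on a rigid bicycle.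
- Weak points: A1 contains a 1,3-diketone (C1/C3), a C6 ketone conjugated to C4=C5, an acidic C7–H, and a C8 tiglate β to the C6 carbonyl, which invites epimerisation and elimination. C6 must still be reduced with the right sense in a flexible ring. The C10 oxygen has to be dehydrated onto C3 to form the furanone, and C12 must be oxidised to the acid level before lactonisation.
- Comparison: for ring formation this road is more dependable than step 13 of the chosen plan, which must force a strained ring shut. Against that, the chosen plan fixes C6, C7 and C8 by reagent control before the ring exists, keeps every carbon at its final oxidation level, and does not make the stereocentre that decides the lactone fusion last under substrate control.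

**Alternative 2:** The cut is C7–C8. In the forward direction, tin–lithium exchange at C8 of a thirteen-membered cyclic allylic ether gives an α-alkoxy organolithium. This rearranges [2,3] (Wittig–Still) onto C7 of a C7=C11 alkene and contracts the ring to the ten-membered carbinol A2.
- Merits: one step forms the C7–C8 bond, two stereocentres and the C11=C13 methylene; the ring that must be cyclised is large and unstrained; no phosphorus chemistry is needed for the methylene group.
- Weak points: the sense at C7 is decided by the folding of a thirteen-membered ring, and a [1,2] shift competes. The C8 stannane must be made and carried as a single enantiomer. A2 has C1 only as a silyl ether and C12 as a protected alcohol, so the furanone carbonyl, the lactone carbonyl and the tiglate all remain to be installed by late oxidations next to an enol ether.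
- Comparison: A2 is ahead of the chosen plan in having the methylene group in place and in avoiding a direct medium-ring closure. The chosen plan offers in return reagent-controlled stereocentres and correct oxidation levels at C1 and C12 from the start, which saves the late redox steps.

**Alternative 3:** The cut is C2–C3. A nine-membered lactone (carbonyl C3, ring oxygen on C10) carries an acetyl group on C10. The methyl ketone enolate (C2) attacks the lactone carbonyl, and loss of water from the hemiketal gives the furanone, so the lactone oxygen becomes the furanone oxygen and the ring becomes the carbocycle A3.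
- Merits: a lactonisation replaces a carbocyclisation as the medium-ring closure; furanone and carbocycle are formed together; no transition-metal step is needed on a complex substrate.
- Weak points: the electrophile is a hindered enoate, so conjugate addition and γ-deprotonation compete with 1,2-attack. The C8 tiglate is a second ester the same enolate can reach. Acylating the tertiary C10 hydroxyl to make the lactone is itself difficult. The key step does nothing for the C6–C7–C8 triad, and C12 still has to be oxidised and lactonised.
- Comparison: the ring-forming event is probably more reliable than metathesis. The chosen plan answers with a key step that itself creates C7, joins the lactone and fixes its fusion, whereas here the triad remains a separate, unsolved task.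

Key step: step 14

**Remark on the chemistry.** C11 of 27 is configurationally labile and is destroyed in step 15; it is drawn as the epimer expected on equilibration (phosphorus trans to C8). Dienol 21 is carried as both C6 epimers.

## Route

Step 1
Reactants: 1 (S)-lactic acid; 2 pivalaldehyde
Product: 3 (2S,5S)-2-tert-butyl-5-methyl-1,3-dioxolan-4-one
Conditions: TsOH·H2O (cat.), H2SO4 (cat.), pentane, reflux, Dean–Stark; crystallisation at −78 °C
Reagents that add atoms: none
Why: Acid-catalysed acetalisation with azeotropic removal of water; the cis acetal is the thermodynamic product and is purified by low-temperature crystallisation, so the lactate configuration is stored in the acetal carbon (self-regeneration of stereocentres).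

Step 2
Reactants: 3 (2S,5S)-2-tert-butyl-5-methyl-1,3-dioxolan-4-one; 4 allyl bromide
Product: 6 (2S,5R)-5-allyl-2-tert-butyl-5-methyl-1,3-dioxolan-4-one, via lithium enolate 5 (not isolated)
Conditions: LiN(iPr)2, THF, −78 °C; then 4, −78 to −20 °C
Reagents that add atoms: none
Why: Enolate alkylation; the planar enolate 5 is attacked on the face opposite the tert-butyl group, so allyl takes the place of the former hydrogen and the future C10 is obtained as (R).

Step 3
Reactants: 6 (2S,5R)-5-allyl-2-tert-butyl-5-methyl-1,3-dioxolan-4-one; 7 N,O-dimethylhydroxylamine hydrochloride
Product: 8 (2R)-2-hydroxy-N-methoxy-N,2-dimethylpent-4-enamide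
Conditions: AlMe3, CH2Cl2, 0 to 40 °C; aq. HCl work-up
Reagents that add atoms: none
Why: Weinreb aminolysis of the acylal-type lactone by the aluminium amide; the hemiacetal alkoxide collapses with loss of pivalaldehyde, which frees the tertiary hydroxyl and leaves an acyl donor that accepts one organometallic equivalent only.

Step 4
Reactants: 9 2,3-dibromopropene; 10 4-methoxybenzyl alcohol
Product: 11 1-{[(2-bromoprop-2-en-1-yl)oxy]methyl}-4-methoxybenzene
Conditions: 50% aq. NaOH, Bu4N(HSO4) (cat.), toluene, rt
Reagents that add atoms: none
Why: Williamson ether synthesis under phase transfer; only the allylic bromide is displaced (direct and allylic displacement give the same ether) and the vinylic bromide is inert.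

Step 5
Reactants: 11 1-{[(2-bromoprop-2-en-1-yl)oxy]methyl}-4-methoxybenzene; 12 trimethylsilylacetylene
Product: 13 {3-[(4-methoxybenzyloxy)methyl]but-3-en-1-yn-1-yl}trimethylsilane
Conditions: Pd(PPh3)2Cl2 (cat.), CuI (cat.), Et3N, THF, 50 °C
Reagents that add atoms: none
Why: Sonogashira coupling of a 2-bromoalkene with a terminal alkyne; it joins C3 to C4 and brings in C2.

Step 6
Reactants: 13 {3-[(4-methoxybenzyloxy)methyl]but-3-en-1-yn-1-yl}trimethylsilane
Product: 14 1-methoxy-4-{[(2-methylidenebut-3-yn-1-yl)oxy]methyl}benzene
Conditions: K2CO3 (cat.), MeOH, 0 °C to rt
Reagents that add atoms: none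
Why: Methanolysis of the alkynyl–silicon bond under catalytic methoxide; ether and alkene are unaffected.

Step 7
Reactants: 8 (2R)-2-hydroxy-N-methoxy-N,2-dimethylpent-4-enamide; 14 1-methoxy-4-{[(2-methylidenebut-3-yn-1-yl)oxy]methyl}benzene
Product: 16 (4R)-4-hydroxy-9-(4-methoxybenzyloxy)-4-methyl-8-methylidenenon-1-en-6-yn-5-one, via lithium acetylide 15 (not isolated)
Conditions: 14 (2.3 equiv), n-BuLi (2.2 equiv), THF, −78 °C; then 8, −78 to 0 °C; aq. NH4Cl
Reagents that add atoms: none
Why: Acylation of an alkynyllithium by a Weinreb amide; the first equivalent of 15 only deprotonates the tertiary hydroxyl (regenerating 14, which is recovered), and the second adds to give a chelated tetrahedral intermediate that releases the ynone on work-up without over-addition.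

Step 8
Reactants: 16 (4R)-4-hydroxy-9-(4-methoxybenzyloxy)-4-methyl-8-methylidenenon-1-en-6-yn-5-one
Product: 17 (2R)-2-allyl-5-[3-(4-methoxybenzyloxy)prop-1-en-2-yl]-2-methylfuran-3(2H)-one
Conditions: (Ph3P)AuCl (5 mol %), AgOTf (5 mol %), toluene, rt
Reagents that add atoms: none
Why: Gold-catalysed 5-endo-dig cycloisomerisation of an α′-hydroxy ynone to the 3(2H)-furanone; the tertiary oxygen adds to the activated alkyne at C3 and the quaternary centre is untouched.

Step 9
Reactants: 17 (2R)-2-allyl-5-[3-(4-methoxybenzyloxy)prop-1-en-2-yl]-2-methylfuran-3(2H)-one; 18 (E)-crotonaldehyde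
Product: 19 (2E)-4-{(2R)-5-[3-(4-methoxybenzyloxy)prop-1-en-2-yl]-2-methyl-3-oxo-2,3-dihydrofuran-2-yl}but-2-enal
Conditions: second-generation Hoveyda–Grubbs catalyst (5 mol %), 18 (5 equiv), CH2Cl2, 40 °C
Reagents that add atoms: none
Why: Olefin cross-metathesis of the allyl group with an excess of the enal gives the E enal under thermodynamic control; the conjugated 1,1-disubstituted alkene at C4 is too hindered and electron-poor to take part.

Step 10
Reactants: 19 (2E)-4-{(2R)-5-[3-(4-methoxybenzyloxy)prop-1-en-2-yl]-2-methyl-3-oxo-2,3-dihydrofuran-2-yl}but-2-enal; 20 vinylmagnesium bromide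
Product: 21 (2R)-2-[(2E)-4-hydroxyhexa-2,5-dien-1-yl]-5-[3-(4-methoxybenzyloxy)prop-1-en-2-yl]-2-methylfuran-3(2H)-one, both epimers at the carbinol carbon C6
Conditions: THF, −78 °C; aq. NH4Cl
Reagents that add atoms: none
Why: Grignard 1,2-addition to the aldehyde, which is far more electrophilic than the vinylogous ester carbonyl of the furanone at this temperature; no facial control is expected or needed because the next step selects the epimer.

Step 11
Reactants: 21 (2R)-2-[(2E)-4-hydroxyhexa-2,5-dien-1-yl]-5-[3-(4-methoxybenzyloxy)prop-1-en-2-yl]-2-methylfuran-3(2H)-one (both C6 epimers)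
Product: 22 (2R)-2-{[(2R,3R)-3-[(1R)-1-hydroxyprop-2-en-1-yl]oxiran-2-yl]methyl}-5-[3-(4-methoxybenzyloxy)prop-1-en-2-yl]-2-methylfuran-3(2H)-one (erythro; 6R,7R,8R,10R)
Conditions: Ti(OiPr)4 (cat.), D-(−)-diisopropyl tartrate (cat.), t-BuOOH (0.55 equiv), 4 Å molecular sieves, CH2Cl2, −20 °C
Reagents that add atoms: tert-butyl hydroperoxide, CC(C)(C)OO
Why: Sharpless asymmetric epoxidation run as a kinetic resolution: with the (S,S)-tartrate the (6R)-epimer is epoxidised fast at its E-disubstituted alkene on the face the catalyst dictates, which sets C7 and C8 and gives the erythro epoxy alcohol. The (6S)-epimer, mismatched at this alkene and reactive only at its slower vinyl group, is left and separated; the trans epoxide follows from the E alkene.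

Step 12
Reactants: 22 erythro epoxy alcohol (6R,7R,8R,10R); 23 diethylphosphonoacetic acid
Product: 24 (1S)-1-[(2S,3R)-3-({(2R)-5-[3-(4-methoxybenzyloxy)prop-1-en-2-yl]-2-methyl-3-oxo-2,3-dihydrofuran-2-yl}methyl)oxiran-2-yl]prop-2-en-1-yl (diethoxyphosphoryl)acetate (threo; 6S,7S,8R,10R)
Conditions: PPh3, diisopropyl azodicarboxylate, toluene, 0 °C to rt
Reagents that add atoms: none
Why: Mitsunobu esterification with inversion at C6 turns the erythro alcohol into the threo ester and installs the phosphonoacetate tether in the same operation; vinyl epoxy carbinols are established substrates for this inversion, and the change of descriptor at C7 is only a change of priorities.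

Step 13
Reactants: 24 threo epoxy phosphonoacetate (6S,7S,8R,10R)
Product: 25 (4Z,6S,7S,8R,10R)-macrocyclic trans-7,8-epoxide 6-(diethylphosphonoacetate): furanone bridged from C3 to C10 by C4–C9, C4 bearing CH2OPMB, C10 bearing methyl
Conditions: second-generation Hoveyda–Grubbs catalyst (15 mol %), toluene (1 mM), 80 °C
Reagents that add atoms: none
Why: Ring-closing metathesis between the C5 vinyl group and the C4 methylidene; in the nine-membered oxacycle only the ring-cis trisubstituted alkene can form, no stereocentre is created, and loss of ethene drives the closure.

Step 14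
Reactants: 25 macrocyclic epoxy phosphonoacetate (4Z,6S,7S,8R,10R)
Product: 27 (4Z,6S,7R,8R,10R,11S)-11-diethoxyphosphoryl 6,12-lactone with free C8 hydroxyl (C15 PMB ether), via lithium carbanion 26 (not isolated)
Conditions: LiN(SiMe3)2 (1.05 equiv), THF, −78 °C to rt; AcOH, −78 °C
Reagents that add atoms: none
Why: Deprotonation of the phosphonoacetate methylene gives the chelated lithium carbanion 26, which attacks C7 from the side opposite the C7–O bond, forming C7–C11 and the γ-lactone and releasing the C8 alkoxide; this alkoxide is protonated at once by the more acidic α-phosphono lactone C–H. The closest known reaction type is the intramolecular alkylation of phosphonoacetate or malonate esters of 2,3-epoxy alcohols. The lactone closes 5-exo-tet. C7 is set by inversion of the epoxide carbon fixed in step 11, and because the tether starts at O6 the new bond must lie on the same side of the lactone as O6, which together with the threo precursor gives the cis ring fusion; C8 keeps its oxygen and configuration, and C11 settles trans to C8 and is erased in step 15. The step needs attack at C7 rather than C8 and needs C6–O anti to C7–O: the first is secured because a collinear backside approach within the tether is possible only at the proximal carbon (five- against six-membered transition state), the second by the threo configuration made in steps 11 and 12. Lithium is chosen to activate the epoxide oxygen, and the temperature is kept low so that the C8 alkoxide does not take over the phosphoryl group.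

Step 15
Reactants: 27 hydroxy phosphono lactone; 28 formaldehyde
Product: 29 (4Z,6S,7R,8R,10R)-8-hydroxy-11(13)-methylidene 6,12-lactone, C15 PMB ether
Conditions: K2CO3, 37% aq. 28, THF, 0 °C
Reagents that add atoms: none
Why: Horner–Wadsworth–Emmons olefination of an α-phosphono lactone with formaldehyde under mild carbonate conditions installs C11=C13 and removes the C11 stereocentre; short contact at 0 °C limits attack of the free C8 hydroxyl on C12.

Step 16
Reactants: 29 hydroxy methylidene lactone; 30 tigloyl chloride
Product: 31 (4Z,6S,7R,8R,10R)-8-O-tigloyl methylidene lactone, C15 PMB ether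
Conditions: pyridine, 4-dimethylaminopyridine (cat.), CH2Cl2, 0 °C to rt
Reagents that add atoms: none
Why: Nucleophile-catalysed acylation of the secondary alcohol with retention at C8; pyridine is used in place of a stronger amine so that the acid chloride is not deconjugated through a vinylketene.

Step 17
Reactants: 31 tiglate PMB ether
Product: 32 target, (4Z,6S,7R,8R,10R)
Conditions: 2,3-dichloro-5,6-dicyano-1,4-benzoquinone, CH2Cl2/pH 7 buffer, 0 °C
Reagents that add atoms: none
Why: Oxidative cleavage of the 4-methoxybenzyl ether (benzylic oxidation to the oxocarbenium ion, then hydrolysis); esters, the methylidene lactone and the dienyl furanone are not oxidised under these buffered conditions.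

## Compound list

1 | (S)-lactic acid | C[C@H](O)C(=O)O | starting material
2 | pivalaldehyde | CC(C)(C)C=O | starting material
3 | (2S,5S)-2-tert-butyl-5-methyl-1,3-dioxolan-4-one | C[C@@H]1O[C@H](C(C)(C)C)OC1=O | intermediate
4 | allyl bromide | C=CCBr | starting material
5 | lithium (2S)-2-tert-butyl-5-methyl-1,3-dioxol-4-olate (enolate of 3, not isolated) | CC1=C([O-])O[C@@H](C(C)(C)C)O1.[Li+] | intermediate
6 | (2S,5R)-5-allyl-2-tert-butyl-5-methyl-1,3-dioxolan-4-one | C[C@]1(CC=C)O[C@H](C(C)(C)C)OC1=O | intermediate
7 | N,O-dimethylhydroxylamine hydrochloride | CNOC.Cl | starting material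
8 | (2R)-2-hydroxy-N-methoxy-N,2-dimethylpent-4-enamide | C=CC[C@@](C)(O)C(=O)N(C)OC | intermediate
9 | 2,3-dibromopropene | C=C(Br)CBr | starting material
10 | 4-methoxybenzyl alcohol | COc1ccc(CO)cc1 | starting material
11 | 1-{[(2-bromoprop-2-en-1-yl)oxy]methyl}-4-methoxybenzene | C=C(Br)COCc1ccc(OC)cc1 | intermediate
12 | trimethylsilylacetylene | C#C[Si](C)(C)C | starting material
13 | {3-[(4-methoxybenzyloxy)methyl]but-3-en-1-yn-1-yl}trimethylsilane | C=C(COCc1ccc(OC)cc1)C#C[Si](C)(C)C | intermediate
14 | 1-methoxy-4-{[(2-methylidenebut-3-yn-1-yl)oxy]methyl}benzene | C=C(COCc1ccc(OC)cc1)C#C | intermediate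
15 | lithium acetylide of 14 (not isolated) | C=C(COCc1ccc(OC)cc1)C#[C-].[Li+] | intermediate
16 | (4R)-4-hydroxy-9-(4-methoxybenzyloxy)-4-methyl-8-methylidenenon-1-en-6-yn-5-one | C=CC[C@@](C)(O)C(=O)C#CC(=C)COCc1ccc(OC)cc1 | intermediate
17 | (2R)-2-allyl-5-[3-(4-methoxybenzyloxy)prop-1-en-2-yl]-2-methylfuran-3(2H)-one | C=CC[C@@]1(C)OC(C(=C)COCc2ccc(OC)cc2)=CC1=O | intermediate
18 | (E)-crotonaldehyde | C/C=C/C=O | starting material
19 | (2E)-4-{(2R)-5-[3-(4-methoxybenzyloxy)prop-1-en-2-yl]-2-methyl-3-oxo-2,3-dihydrofuran-2-yl}but-2-enal | O=C/C=C/C[C@@]1(C)OC(C(=C)COCc2ccc(OC)cc2)=CC1=O | intermediate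
20 | vinylmagnesium bromide | C=C[Mg]Br | starting material
21 | (2R)-2-[(2E)-4-hydroxyhexa-2,5-dien-1-yl]-5-[3-(4-methoxybenzyloxy)prop-1-en-2-yl]-2-methylfuran-3(2H)-one, both C6 epimers (carbinol carbon left undefined) | C=CC(O)/C=C/C[C@@]1(C)OC(C(=C)COCc2ccc(OC)cc2)=CC1=O | intermediate
22 | (2R)-2-{[(2R,3R)-3-[(1R)-1-hydroxyprop-2-en-1-yl]oxiran-2-yl]methyl}-5-[3-(4-methoxybenzyloxy)prop-1-en-2-yl]-2-methylfuran-3(2H)-one (erythro; 6R,7R,8R,10R) | C=C[C@@H](O)[C@H]1O[C@@H]1C[C@@]2(C)OC(C(=C)COCc3ccc(OC)cc3)=CC2=O | intermediate
23 | diethylphosphonoacetic acid | CCOP(=O)(CC(=O)O)OCC | starting material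
24 | (1S)-1-[(2S,3R)-3-({(2R)-5-[3-(4-methoxybenzyloxy)prop-1-en-2-yl]-2-methyl-3-oxo-2,3-dihydrofuran-2-yl}methyl)oxiran-2-yl]prop-2-en-1-yl (diethoxyphosphoryl)acetate (threo; 6S,7S,8R,10R) | CCOP(=O)(OCC)CC(=O)O[C@@H](C=C)[C@H]1O[C@@H]1C[C@@]2(C)OC(C(=C)COCc3ccc(OC)cc3)=CC2=O | intermediate
25 | (4Z,6S,7S,8R,10R)-macrocyclic trans-7,8-epoxide 6-(diethylphosphonoacetate), C15 PMB ether (key-step precursor) | CCOP(=O)(OCC)CC(=O)O[C@H]1/C=C(/COCc4ccc(OC)cc4)C2=CC(=O)[C@@](C)(C[C@H]3O[C@H]13)O2 | intermediate
26 | lithium carbanion of 25 at the phosphonoacetate carbon (not isolated) | CCOP(=O)(OCC)[CH-]C(=O)O[C@H]1/C=C(/COCc4ccc(OC)cc4)C2=CC(=O)[C@@](C)(C[C@H]3O[C@H]13)O2.[Li+] | intermediate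
27 | (4Z,6S,7R,8R,10R,11S)-11-diethoxyphosphoryl cis-fused 6,12-lactone with free C8 hydroxyl, C15 PMB ether (key-step product) | CCOP(=O)(OCC)[C@@H]1C(=O)O[C@H]2/C=C(/COCc4ccc(OC)cc4)C3=CC(=O)[C@@](C)(C[C@@H](O)[C@@H]12)O3 | intermediate
28 | formaldehyde | C=O | starting material
29 | (4Z,6S,7R,8R,10R)-8-hydroxy-11(13)-methylidene 6,12-lactone, C15 PMB ether | C=C1C(=O)O[C@H]2/C=C(/COCc4ccc(OC)cc4)C3=CC(=O)[C@@](C)(C[C@@H](O)[C@@H]12)O3 | intermediate
30 | tigloyl chloride, (E)-2-methylbut-2-enoyl chloride | C/C=C(\C)C(=O)Cl | starting material
31 | (4Z,6S,7R,8R,10R)-8-O-tigloyl 11(13)-methylidene 6,12-lactone, C15 PMB ether | C=C1C(=O)O[C@H]2/C=C(/COCc4ccc(OC)cc4)C3=CC(=O)[C@@](C)(C[C@@H](OC(=O)/C(C)=C/C)[C@@H]12)O3 | intermediate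
32 | target CNP0269689.6, (4Z,6S,7R,8R,10R) | C=C1C(=O)O[C@H]2/C=C(/CO)C3=CC(=O)[C@@](C)(C[C@@H](OC(=O)/C(C)=C/C)[C@@H]12)O3 | target

## Step count and least certain steps

Total: 17 steps. Longest linear sequence: 14 steps (steps 1–3 and 7–17); the enyne branch (steps 4–6) has 3 steps.

**Step 14 (key step).** The most likely failure is that the doubly stabilised carbanion does not reach the backside of C7 while the ring holds C6–O and C7–O away from an anti arrangement. Forcing the reaction by heat then invites transfer of the phosphoryl group to the C8 alkoxide (the Wadsworth–Emmons cyclopropanation pathway) or translactonisation. Fallback: reverse the order of the two ring closures. Starting from open-chain ester 24, the same base treatment (LiN(SiMe3)2, THF) opens the epoxide without any ring constraint and gives the open-chain hydroxy phosphono lactone F1, in which the C5 vinyl group and the C8 side chain are held cis on the lactone. Ring-closing metathesis of F1 with the second-generation Hoveyda–Grubbs catalyst then closes C4=C5 and returns to the route at 27.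

**Step 13.** Ring closure onto the conjugated 1,1-disubstituted alkene may be slower than intermolecular metathesis at the C5 vinyl group, which carries an electron-withdrawing allylic ester, so that oligomerisation and catalyst decay win. Fallback: close the ring on a different substrate. Starting from epoxy alcohol 22, whose free allylic hydroxyl activates the adjacent vinyl group, metathesis gives the macrocyclic erythro epoxy alcohol F2 (6R,7R,8R,10R). Mitsunobu esterification of F2 with 23 then inverts C6 within the ring and returns to the route at 25.

**Step 11.** Discrimination between the two C6 epimers may be incomplete, and the unwanted epimer is slowly epoxidised at its vinyl group; by design half of the material is not used. Fallback: set C6 when the C5–C6 bond is formed. Starting from enal 19, a catalytic enantioselective vinyl addition (Zn(CH=CH2)2 with a chiral amino alcohol ligand of the appropriate hand) gives the single (6R)-dienol F3. The same titanium–tartrate epoxidation is then a matched diastereoselective reaction run to full conversion and returns to the route at 22.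

**Step 12.** With the bulky, moderately acidic phosphonoacetic acid the substitution may divert to attack at the vinyl terminus (allylic transposition) or to elimination instead of clean inversion. Fallback: separate the inversion from the introduction of phosphorus. Starting from 22, Mitsunobu esterification with chloroacetic acid, a small and more acidic partner, gives the inverted threo chloroacetate F4. A Michaelis–Arbuzov reaction of F4 with P(OEt)3 (NaI catalysis) then builds the phosphonate and returns to the route at 24.

**Step 15.** Under carbonate the free C8 hydroxyl may attack C12 and shift the lactone from the C6 to the C8 oxygen before or after olefination. Fallback: cap the C8 oxygen first. Starting from 27, acylation with 30 (pyridine, 4-dimethylaminopyridine) gives the 8-O-tigloyl phosphono lactone F5. The Horner–Wadsworth–Emmons reaction of F5 with 28 then returns to the route at 31, bypassing 29.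

## Further compounds

F1 | step 14 | open-chain hydroxy phosphono lactone: cis-4-vinyl γ-lactone bearing the (R)-carbinol side chain to the furanone (6S,7R,8R,10R,11S) | CCOP(=O)(OCC)[C@@H]1C(=O)O[C@@H](C=C)[C@H]1[C@H](O)C[C@@]2(C)OC(C(=C)COCc3ccc(OC)cc3)=CC2=O
F2 | step 13 | macrocyclic erythro epoxy alcohol (4Z,6R,7R,8R,10R), C15 PMB ether | O[C@@H]1/C=C(/COCc4ccc(OC)cc4)C2=CC(=O)[C@@](C)(C[C@H]3O[C@H]13)O2
F3 | step 11 | (6R)-epimer of dienol 21 | C=C[C@@H](O)/C=C/C[C@@]1(C)OC(C(=C)COCc2ccc(OC)cc2)=CC1=O
F4 | step 12 | threo chloroacetate of the epoxy alcohol (6S,7S,8R,10R) | ClCC(=O)O[C@@H](C=C)[C@H]1O[C@@H]1C[C@@]2(C)OC(C(=C)COCc3ccc(OC)cc3)=CC2=O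
F5 | step 15 | 8-O-tigloyl derivative of phosphono lactone 27 | CCOP(=O)(OCC)[C@@H]1C(=O)O[C@H]2/C=C(/COCc4ccc(OC)cc4)C3=CC(=O)[C@@](C)(C[C@@H](OC(=O)/C(C)=C/C)[C@@H]12)O3
A1 | alternative 1 | (Z)-cyclodec-4-ene-1,3,6-trione with C8 tiglate, C10 triethylsilyl ether and protected C12 and C15 hydroxyls | O=C1CC(=O)/C(COCc2ccc(OC)cc2)=C\C(=O)[C@H](C(=C)CO[Si](C)(C)C(C)(C)C)[C@H](OC(=O)/C(C)=C/C)C[C@@]1(C)O[Si](CC)(CC)CC
A2 | alternative 2 | ten-membered C8 carbinol with C11 methylidene, C1, C6 and C12 silyl ethers | C=C(CO[Si](C)(C)C(C)(C)C)[C@H]1[C@@H](O[Si](C)(C)C(C)(C)C)/C=C(/COCc3ccc(OC)cc3)C2=C[C@@H](O[Si](C)(C)C(C)(C)C)[C@@](C)(C[C@H]1O)O2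
A3 | alternative 3 | furanone-bridged cyclodecadiene bis-silyl ether with C8 tiglate | C=C(CO[Si](C)(C)C(C)(C)C)[C@H]1[C@@H](O[Si](C)(C)C(C)(C)C)/C=C(/COCc3ccc(OC)cc3)C2=CC(=O)[C@@](C)(C[C@H]1OC(=O)/C(C)=C/C)O2
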